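If a flask levels off, stop reading percentages and take the plateau ratio: monomer in chains over free monomer, both as fractions of the charge.

the same everywhere: initiator 0.34 mM
- Wednesday's: free monomer 0.067 M; transfer agent 4.8 mM; run made earlier
- Tuesday's: free monomer 0.12 M; transfer agent 4.8 mM; run made earlier
- Sunday's: free monomer 0.13 M; transfer agent 4.8 mM; run made earlier
- larch: free monomer 0.16 M; transfer agent 4.80 mM; time 10 d
- elm: free monomer 0.080 M; transfer agent 4.80 mM; time 10 d

| run | time / d | monomer in chains / % | free monomer / % |
|---|---|---|---|
| Wednesday's | 1.25 | 31.0 | 67.7 |
| Wednesday's | 3.00 | 30.3 | 67.9 |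
| Wednesday's | 4.00 | 31.5 | 69.6 |
| Wednesday's | 6.00 | 30.9 | 69.4 |
| Wednesday's | 8.00 | 29.5 | 68.9 |
| Tuesday's | 0.625 | 40.4 | 59.6 |
| Tuesday's | 1.04 | 42.5 | 58.6 |
| Tuesday's | 2.08 | 39.6 | 59.2 |
| Tuesday's | 4.00 | 41.0 | 59.2 |
| Tuesday's | 8.00 | 40.4 | 59.5 |
| Sunday's | 0.625 | 40.3 | 59.2 |
| Sunday's | 1.04 | 42.1 | 58.6 |
| Sunday's | 2.08 | 40.2 | 58.7 |
| Sunday's | 4.00 | 41.6 | 58.1 |
| Sunday's | 8.00 | 42.2 | 59.6 |

(standard deviation of a reading: 1 percentage point)

- the average divides the monomer in chains by the number of chains begun, living and dead together
- the earlier runs do not show the number of chains; that part of a forecast is a guess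

1. which of the two ends with the longer chains by the average number of monomer units in a chain (chains begun, living or dead) ("neither" if they lie within 10%) (larch / elm / neither)
2. average number of monomer units in a chain (chains begun, living or dead) at the end, larch
3. average number of monomer units in a chain (chains begun, living or dead) at the end, elm

Take the means of Wednesday's run and Sunday's: their plateau ratios read 0.446 and 0.702. Now go to logarithms. The charge of free monomer climbs 0.288 of a power of ten and the ratio 0.197, so the ratio gains 0.683 powers of ten per power of ten of charge; call this slope the plateau exponent. Carried from Sunday's charge, it gives larch a ratio of 0.809, which puts 44.7% of the charge in chains. Carried from Wednesday's, it gives elm 0.503, which puts 33.5% in chains.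

For length, use the bench rule of one chain per initiator charged: multiply the chained fraction by the charge of free monomer over the charge of initiator. Larch gets 210 and elm 78.8, so reckon larch the longer. The rule ends where something else begins chains. Transfer agent stands at 14.1 times the initiator's charge, and the runs show no count of chains. Bet that transfer agent begins none. On that bet both figures are floors: initiator lost without beginning a chain leaves fewer chains and a greater length.

The forecast names larch, with 14 for larch and 5.5 for elm: “The number of chains is a guess”. The flask gives larch, with 551 for larch and 298 for elm.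

    free monomer + initiator → living end + monomer in chains (k = 2.80 L mol⁻¹ h⁻¹)
    free monomer + living end → monomer in chains + living end, rate k2*[living end]*[free monomer] (k = 4100 L mol⁻¹ h⁻¹)
    living end + transfer agent → dead chain (kL = 190 L mol⁻¹ h⁻¹)
    initiator + monomer in chains → spent initiator A (k = 1.40 L mol⁻¹ h⁻¹)
    2 initiator → spent initiator B (k = 2300 L mol⁻¹ h⁻¹)

Larch ends with 44.7% in chains and 55.3% free, a ratio of 0.808 against the reckoned 0.809, and it keeps 0% of its initiator. Its dead chain comes to 0.382 of the initiator charge, and its length of 551 stands above the reckoned floor of 210. Now try the neighbouring flask, elm with 0.32 M of free monomer. The exponent carried from Wednesday's run gives a ratio of 1.30, hence 43.5% free. That flask ends with 44.9% free and a length of 1010.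

(The runs stem from a simulated flask from invented constants, noise included.)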